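**Retrosynthetic overview**

1. The target is umbelliferone O-alkylated by a five-carbon chain that carries a secondary/tertiary 2,3-diol and, on its far CH2, C5 of an α-methylene-γ-butyrolactone. The chain is cut between that CH2 and the tertiary carbinol carbon.
2. Enabling feature: the lactone ring oxygen on C5 lies 1,3 to the tertiary hydroxyl (O–C5–CH2–C(OH)Me). With C5 at the ketone level the CH2 becomes an enol carbon, and the carbinol carbon becomes a methyl ketone whose neighbouring O-bearing CH (next to the aryloxymethyl group) activates it and controls its faces.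
3. This gives a Mukaiyama aldol between a coumarin-bearing (R)-α-silyloxy methyl ketone and the terminal enol silane of a 2-phosphono-4-oxopentanoate. The phosphonate fixes the enolization site (dianion), masks the exo-methylene and delivers it by Horner–Wadsworth–Emmons reaction at the end.
4. Ring order: the coumarin bicycle is bought intact; the γ-lactone is closed after the key step by chelate-controlled reduction and lactonization; then exo-methylene; then desilylation.

Key step: step 6

Remark: the phosphonate-bearing carbon of the keto ester series is epimerizable and is carried as a mixture of epimers (drawn without descriptor); it becomes sp2 in step 8.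

**Step 1**
Reactants: 1 umbelliferone (7-hydroxy-2H-chromen-2-one); 2 (2S)-2-hydroxybut-3-en-1-yl 4-methylbenzenesulfonate
Product: 3 7-{[(2S)-2-hydroxybut-3-en-1-yl]oxy}-2H-chromen-2-one
Conditions: K2CO3 (1.5 equiv), DMF, 60 °C
Reagents that add atoms: none
Why: Williamson ether synthesis in which the phenoxide of 1 (pKa about 8) should displace the primary tosylate by SN2 under mild carbonate conditions that do not touch the secondary allylic carbinol centre, so the (S) configuration is carried over unchanged.

**Step 2**
Reactants: 3 7-{[(2S)-2-hydroxybut-3-en-1-yl]oxy}-2H-chromen-2-one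
Product: 4 7-{[(2S)-2-[(tert-butyldimethylsilyl)oxy]but-3-en-1-yl]oxy}-2H-chromen-2-one
Conditions: TBSCl, imidazole, DMF, rt
Reagents that add atoms: tert-butyldimethylsilyl chloride, CC(C)(C)[Si](C)(C)Cl
Why: Standard imidazole-mediated silylation of a secondary alcohol, giving a bulky non-chelating silyl ether that tolerates the Wacker step and later enforces the Felkin–Anh mode in step 6.

**Step 3**
Reactants: 4 7-{[(2S)-2-[(tert-butyldimethylsilyl)oxy]but-3-en-1-yl]oxy}-2H-chromen-2-one
Product: 5 7-{[(2R)-2-[(tert-butyldimethylsilyl)oxy]-3-oxobutyl]oxy}-2H-chromen-2-one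
Conditions: Pd(quinox)Cl2 (5 mol %), AgSbF6 (12 mol %), aq. TBHP (70%), CH2Cl2, 0 °C → rt
Reagents that add atoms: tert-butyl hydroperoxide, CC(C)(C)OO
Why: Peroxide-mediated Wacker-type oxidation with a quinoline–oxazoline Pd(II) catalyst is Markovnikov-selective for protected allylic alcohols and should give the methyl ketone without epimerizing the α-silyloxy centre (the S to R change is only a CIP priority change), while the electron-poor coumarin C3=C4 bond is not a substrate.

**Step 4**
Reactants: 6 triethyl phosphonoacetate; 7 chloroacetone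
Product: 8 ethyl 2-(diethoxyphosphoryl)-4-oxopentanoate (racemic)
Conditions: NaH, THF, 0 °C; then 7, NaI (cat.), 0 °C → rt
Reagents that add atoms: none
Why: SN2 C-alkylation of the sodium phosphonoacetate carbanion by the α-chloro ketone, the standard entry to 2-phosphono-4-oxoalkanoates.

**Step 5**
Reactants: 8 ethyl 2-(diethoxyphosphoryl)-4-oxopentanoate
Product: 10 ethyl 2-(diethoxyphosphoryl)-4-[(triethylsilyl)oxy]pent-4-enoate, via dilithium dianion 9 (not isolated)
Conditions: LDA (2.05 equiv), THF, −78 °C; TESCl (1.05 equiv), −78 °C; AcOH (1.0 equiv), −78 °C, then pH 7 buffer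
Reagents that add atoms: chlorotriethylsilane, CC[Si](CC)(CC)Cl
Why: Dianion regiocontrol as in β-dicarbonyl dianion chemistry, in which the first equivalent of LDA removes the phosphonoacetate C–H, the second can then deprotonate only the remote methyl group because the CH2 next to the carbanion is electronically and sterically shielded, and the hard terminal enolate oxygen is silylated selectively before the stabilized carbanion is re-protonated.

**Step 6**
Reactants: 5 7-{[(2R)-2-[(tert-butyldimethylsilyl)oxy]-3-oxobutyl]oxy}-2H-chromen-2-one; 10 ethyl 2-(diethoxyphosphoryl)-4-[(triethylsilyl)oxy]pent-4-enoate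
Product: 11 ethyl (6S,7R)-7-[(tert-butyldimethylsilyl)oxy]-2-(diethoxyphosphoryl)-6-hydroxy-6-methyl-4-oxo-8-[(2-oxo-2H-chromen-7-yl)oxy]octanoate (C2 epimers)
Conditions: BF3·OEt2 (3 equiv; 5 pre-complexed, then 10), CH2Cl2, −78 → −40 °C; aq. NaHCO3
Reagents that add atoms: none
Why: BF3 binds the ketone oxygen of 5 in a monodentate way and the terminal CH2 of enol silane 10 attacks the carbonyl carbon through an open transition state, after which fluoride transfer releases Et3SiF and leaves a boron aldolate that is hydrolysed on work-up. The closest known reaction type is the Mukaiyama aldol addition of a methyl-ketone enol silane to an α-oxygenated ketone. No ring is closed in this step; the lactone ring is closed in step 7 from the β-hydroxy ketone made here. The new tertiary carbinol centre is controlled by the adjacent silyloxy-bearing stereocentre in the polar Felkin–Anh (Cornforth) sense, with the C–OTBS bond anti to the incoming nucleophile, the aryloxymethyl group inside and attack past the hydrogen, which should give the (6S) centre next to (7R) as the target requires. The step needs site selectivity in the nucleophile, fixed by the regiodefined terminal enol silane; chemoselectivity for the ketone over the coumarin lactone and the ester, expected from the higher electrophilicity of the BF3-bound α-silyloxy ketone; and facial selectivity, secured by the bulky non-chelating TBS ether together with a monodentate Lewis acid, which shut down the chelate pathway leading to the epimer. In one operation the step joins the two halves, installs every carbon of the target except the exo-methylene carbon and creates the 1,3-ketol that relays stereochemistry to the lactone carbon.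

**Step 7**
Reactants: 11 ethyl (6S,7R)-7-[(tert-butyldimethylsilyl)oxy]-2-(diethoxyphosphoryl)-6-hydroxy-6-methyl-4-oxo-8-[(2-oxo-2H-chromen-7-yl)oxy]octanoate
Product: 14 diethyl {(5R)-5-[(2S,3R)-3-[(tert-butyldimethylsilyl)oxy]-2-hydroxy-2-methyl-4-[(2-oxo-2H-chromen-7-yl)oxy]butyl]-2-oxooxolan-3-yl}phosphonate (C3 epimers), via diethylboron chelate 12 (not isolated), via syn-diol ester 13 (not isolated)
Conditions: Et2BOMe, THF/MeOH (4:1), −78 °C; NaBH4, −78 °C; MeOH co-evaporation (boron leaves as Et2BOMe); then PPTS (cat.), toluene, 50 °C
Reagents that add atoms: none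
Why: Narasaka–Prasad reduction in which the tertiary alkoxide and the ketone are tied in a six-membered dialkylboron chelate with the large silyloxy-bearing substituent equatorial, external hydride adds axially to give the 1,3-syn (4R,6S) diol, and acid then closes the γ-lactone by 5-exo-trig acyl substitution of the ethyl ester.

**Step 8**
Reactants: 14 diethyl {(5R)-5-[(2S,3R)-3-[(tert-butyldimethylsilyl)oxy]-2-hydroxy-2-methyl-4-[(2-oxo-2H-chromen-7-yl)oxy]butyl]-2-oxooxolan-3-yl}phosphonate
Product: 15 7-{[(2R,3S)-2-[(tert-butyldimethylsilyl)oxy]-3-hydroxy-3-methyl-4-[(2S)-4-methylidene-5-oxooxolan-2-yl]butyl]oxy}-2H-chromen-2-one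
Conditions: K2CO3, 37% aq. HCHO, THF, 0 °C → rt
Reagents that add atoms: formaldehyde, C=O
Why: Horner–Wadsworth–Emmons olefination of the α-phosphono lactone with formaldehyde under mild carbonate conditions is the standard late-stage entry to α-methylene-γ-butyrolactones, both C3 epimers converge on the single exocyclic alkene, and no stereocentre is touched (the lactone descriptor changes from R to S only by CIP priority).

**Step 9**
Reactants: 15 7-{[(2R,3S)-2-[(tert-butyldimethylsilyl)oxy]-3-hydroxy-3-methyl-4-[(2S)-4-methylidene-5-oxooxolan-2-yl]butyl]oxy}-2H-chromen-2-one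
Product: 16 7-{[(2R,3S)-2,3-dihydroxy-3-methyl-4-[(2S)-4-methylidene-5-oxooxolan-2-yl]butyl]oxy}-2H-chromen-2-one (target)
Conditions: HF·pyridine, THF/pyridine, 0 °C → rt
Reagents that add atoms: none
Why: Acidic fluoride cleavage of the secondary TBS ether is non-basic enough to spare the α-methylene lactone (a Michael acceptor), the coumarin and the tertiary alcohol, and it should release the target without touching a stereocentre.

**Compound list**

1 | umbelliferone (7-hydroxy-2H-chromen-2-one) | Oc1ccc2ccc(=O)oc2c1 | starting material
2 | (2S)-2-hydroxybut-3-en-1-yl 4-methylbenzenesulfonate | C=C[C@H](O)COS(=O)(=O)c1ccc(C)cc1 | starting material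
3 | 7-{[(2S)-2-hydroxybut-3-en-1-yl]oxy}-2H-chromen-2-one | C=C[C@H](O)COc1ccc2ccc(=O)oc2c1 | intermediate
4 | 7-{[(2S)-2-[(tert-butyldimethylsilyl)oxy]but-3-en-1-yl]oxy}-2H-chromen-2-one | C=C[C@H](O[Si](C)(C)C(C)(C)C)COc1ccc2ccc(=O)oc2c1 | intermediate
5 | 7-{[(2R)-2-[(tert-butyldimethylsilyl)oxy]-3-oxobutyl]oxy}-2H-chromen-2-one | CC(=O)[C@H](O[Si](C)(C)C(C)(C)C)COc1ccc2ccc(=O)oc2c1 | intermediate
6 | triethyl phosphonoacetate | CCOC(=O)CP(=O)(OCC)OCC | starting material
7 | chloroacetone | CC(=O)CCl | starting material
8 | ethyl 2-(diethoxyphosphoryl)-4-oxopentanoate (racemic) | CCOC(=O)C(CC(C)=O)P(=O)(OCC)OCC | intermediate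
9 | dilithium dianion of 8 (C2 carbanion, terminal C4 enolate) | [Li+].[Li+].CCOC(=O)[C-](CC(=C)[O-])P(=O)(OCC)OCC | intermediate
10 | ethyl 2-(diethoxyphosphoryl)-4-[(triethylsilyl)oxy]pent-4-enoate | CCOC(=O)C(CC(=C)O[Si](CC)(CC)CC)P(=O)(OCC)OCC | intermediate
11 | ethyl (6S,7R)-7-[(tert-butyldimethylsilyl)oxy]-2-(diethoxyphosphoryl)-6-hydroxy-6-methyl-4-oxo-8-[(2-oxo-2H-chromen-7-yl)oxy]octanoate (C2 epimers) | CCOC(=O)C(CC(=O)C[C@](C)(O)[C@H](O[Si](C)(C)C(C)(C)C)COc1ccc2ccc(=O)oc2c1)P(=O)(OCC)OCC | intermediate
12 | diethylboron chelate of 11 (6-O-diethylboryl ether, boron coordinated to the C4 ketone) | CCOC(=O)C(CC(=O)C[C@](C)(OB(CC)CC)[C@H](O[Si](C)(C)C(C)(C)C)COc1ccc2ccc(=O)oc2c1)P(=O)(OCC)OCC | intermediate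
13 | ethyl (4R,6S,7R)-7-[(tert-butyldimethylsilyl)oxy]-2-(diethoxyphosphoryl)-4,6-dihydroxy-6-methyl-8-[(2-oxo-2H-chromen-7-yl)oxy]octanoate (C2 epimers) | CCOC(=O)C(C[C@H](O)C[C@](C)(O)[C@H](O[Si](C)(C)C(C)(C)C)COc1ccc2ccc(=O)oc2c1)P(=O)(OCC)OCC | intermediate
14 | diethyl {(5R)-5-[(2S,3R)-3-[(tert-butyldimethylsilyl)oxy]-2-hydroxy-2-methyl-4-[(2-oxo-2H-chromen-7-yl)oxy]butyl]-2-oxooxolan-3-yl}phosphonate (C3 epimers) | CCOP(=O)(OCC)C1C[C@@H](C[C@](C)(O)[C@H](O[Si](C)(C)C(C)(C)C)COc2ccc3ccc(=O)oc3c2)OC1=O | intermediate
15 | 7-{[(2R,3S)-2-[(tert-butyldimethylsilyl)oxy]-3-hydroxy-3-methyl-4-[(2S)-4-methylidene-5-oxooxolan-2-yl]butyl]oxy}-2H-chromen-2-one | C=C1C[C@@H](C[C@](C)(O)[C@H](O[Si](C)(C)C(C)(C)C)COc2ccc3ccc(=O)oc3c2)OC1=O | intermediate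
16 | 7-{[(2R,3S)-2,3-dihydroxy-3-methyl-4-[(2S)-4-methylidene-5-oxooxolan-2-yl]butyl]oxy}-2H-chromen-2-one | C=C1C[C@@H](C[C@](C)(O)[C@H](O)COc2ccc3ccc(=O)oc3c2)OC1=O | target

**Step count and risks**

Total step count: 9. Longest linear sequence: 7 steps (1, 2, 3, 6, 7, 8, 9); the phosphonate branch (steps 4 and 5) joins at step 6.

Steps most likely to fail, in order of risk:

Step 6 (key aldol). C–C bond formation at the hindered, only moderately activated ketone may be slow. On warming, the enol silane can be lost by protodesilylation, the boron aldolate can revert by retro-aldol cleavage, and the Felkin preference can erode. The fallback replaces the aldol by an allylation that makes the same bond. Setting out from 6 and 5, 6 would be alkylated (NaH, THF/DMF, cat. NaI) with 2-(chloromethyl)allyl(trimethyl)silane to ethyl 2-(diethoxyphosphoryl)-4-[(trimethylsilyl)methyl]pent-4-enoate F1, a regiodefined and storable 2-substituted allylsilane. Hosomi–Sakurai addition of F1 to 5 (TiCl4 or BF3·OEt2, CH2Cl2, −78 °C; same Felkin–Anh model) should give the homoallylic tertiary alcohol ethyl (6S,7R)-7-[(tert-butyldimethylsilyl)oxy]-2-(diethoxyphosphoryl)-6-hydroxy-6-methyl-4-methylidene-8-[(2-oxo-2H-chromen-7-yl)oxy]octanoate F2, which has no retro-aldol channel. Lemieux–Johnson cleavage of its 1,1-disubstituted alkene (cat. OsO4, NaIO4, 2,6-lutidine, dioxane/H2O; the electron-poor coumarin double bond should react far more slowly) would return to the route at 11.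

Step 5 (regiodefined enol silane). The second deprotonation may be incomplete, or proton exchange may lead to the internal enolate. Silylation may also occur at the phosphonoacetate carbanion, and the enol silane may hydrolyse during work-up. The fallback fixes the regiochemistry by construction instead of by deprotonation. Setting out from 6, alkylation (NaH, THF) with freshly prepared 2-methoxyallyl bromide should give ethyl 2-(diethoxyphosphoryl)-4-methoxypent-4-enoate F3, whose enol ether can only be terminal. F3 would be used in place of 10 in a Lewis acid-promoted aldol-type addition to 5 (BF3·OEt2, CH2Cl2, −78 °C). Mildly acidic aqueous work-up would hydrolyse the enol ether/oxocarbenium stage to the ketone, so the route is rejoined at 11.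

Step 7 (syn reduction and lactonization). Facial discrimination in hydride delivery may be poor, because the chelate on a tertiary alkoxide forms slowly and its axial methyl group hinders the axial hydride trajectory; this would give the C4 epimer. The fallback uses catalyst control instead of substrate chelate control. Setting out from 11, Noyori-type hydrogenation of the γ-keto ester with a Ru(II)–BINAP catalyst (H2, EtOH; ester- and phosphoryl-directed; ligand antipode chosen for the (4R) alcohol) should give 13. This lactonizes under the same PPTS conditions, so the route is rejoined at 14. This fallback makes no compound outside the list (F0).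

**Further compounds**

F1 | step 6 | ethyl 2-(diethoxyphosphoryl)-4-[(trimethylsilyl)methyl]pent-4-enoate | CCOC(=O)C(CC(=C)C[Si](C)(C)C)P(=O)(OCC)OCC
F2 | step 6 | ethyl (6S,7R)-7-[(tert-butyldimethylsilyl)oxy]-2-(diethoxyphosphoryl)-6-hydroxy-6-methyl-4-methylidene-8-[(2-oxo-2H-chromen-7-yl)oxy]octanoate (C2 epimers) | CCOC(=O)C(CC(=C)C[C@](C)(O)[C@H](O[Si](C)(C)C(C)(C)C)COc1ccc2ccc(=O)oc2c1)P(=O)(OCC)OCC
F3 | step 5 | ethyl 2-(diethoxyphosphoryl)-4-methoxypent-4-enoate | CCOC(=O)C(CC(=C)OC)P(=O)(OCC)OCC
F0 | step 7 | none | none
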